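Assumption: the stereocentre in the SMILES is (3R) (CIP order C2 > aryl > C4 > H), and a telescoped one-pot sequence is counted as one step.

## Retrosynthetic overview

1. Licoricidin comes from global deprotection of the protected isoflavan 13 (7-OTIPS, 2′,4′-bis-OMOM).
2. The pyran ring is the only ring formed. It is closed last, by a 6-endo aryl-radical cyclisation of the o-iodoaryl 2-arylallyl ether 12 that makes the C4–C4a bond; C3 is set in the same step by enantioselective H-atom transfer.
3. Ether 12 comes from a Mitsunobu coupling of the A-ring iodophenol 11 with the B-ring 2-arylallyl alcohol 6 (forms O1–C2).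
4. Both 6 and 11 come from one intermediate, 2-prenyl-1,3-bis(MOM)resorcinol 4. Compound 6 is made by ortho-metalation, borylation and Suzuki coupling. Compound 11 is made by deprotection, mono-methylation, silylation, meta C–H borylation/oxidation and ortho-iodination.
5. Compound 4 comes from resorcinol and prenyl bromide by directed ortho-metalation. Both benzene rings are carried intact from resorcinol.

## Route

**Step 1**
Reactants: 1 resorcinol
Product: 2 1,3-bis(methoxymethoxy)benzene
Conditions: MOMCl (2.5 equiv), i-Pr2NEt, CH2Cl2, 0 °C → rt
Reagents that add atoms: chloromethyl methyl ether, COCCl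
Why: Base-mediated O-alkylation (acetal protection) of both phenols; the MOM groups are the directing groups for the next two metalations.

**Step 2**
Reactants: 2; 3 prenyl bromide (1-bromo-3-methylbut-2-ene)
Product: 4 1,3-bis(methoxymethoxy)-2-(3-methylbut-2-en-1-yl)benzene
Conditions: n-BuLi, THF, 0 °C → rt; then CuI (10 mol %), 3, −78 °C → rt
Reagents that add atoms: none (prenyl comes from reactant 3)
Why: Directed ortho-metalation at the doubly activated C2 between the two OMOM groups, then copper-mediated SN2 allylation to give the linear prenyl group.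

**Step 3**
Reactants: 4; 5 2-bromoprop-2-en-1-ol
Product: 6 2-[2,4-bis(methoxymethoxy)-3-(3-methylbut-2-en-1-yl)phenyl]prop-2-en-1-ol
Conditions: n-BuLi, TMEDA, THF, −20 → 0 °C; B(OMe)3, −78 °C → rt; then 5, Pd(dppf)Cl2 (3 mol %), aq K3PO4, 60 °C (one pot)
Reagents that add atoms: none (boron is not retained; the allyl alcohol unit comes from reactant 5)
Why: A second directed ortho-metalation can only occur ortho to an OMOM group (C4 and C6 are equivalent), and the aryl boronate formed in situ undergoes Suzuki–Miyaura coupling with the vinyl bromide.

**Step 4**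
Reactants: 4
Product: 7 2-(3-methylbut-2-en-1-yl)benzene-1,3-diol (2-prenylresorcinol)
Conditions: 2 M HCl, MeOH, 40 °C
Reagents that add atoms: none
Why: Acid-catalysed hydrolysis of the MOM acetals; dilute acid at 40 °C is too mild to cyclise the o-prenylphenol to a 2,2-dimethylchroman.

**Step 5**
Reactants: 7
Product: 8 3-methoxy-2-(3-methylbut-2-en-1-yl)phenol
Conditions: K2CO3 (1.1 equiv), MeI (1.0 equiv), acetone, rt; recovered 7 recycled
Reagents that add atoms: iodomethane, CI
Why: Williamson O-methylation; the two hydroxyls are equivalent, so only mono- versus bis-alkylation has to be controlled (statistical, limiting MeI).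

**Step 6**
Reactants: 8
Product: 9 [3-methoxy-2-(3-methylbut-2-en-1-yl)phenoxy]triisopropylsilane
Conditions: TIPSOTf, 2,6-lutidine, CH2Cl2, 0 °C
Reagents that add atoms: triisopropylsilyl triflate, CC(C)[Si](C(C)C)(C(C)C)OS(=O)(=O)C(F)(F)F
Why: Silyl ether formation with the reactive triflate on a hindered phenol; the TIPS group later shields the adjacent ring position (step 8) and removes a phenolic O–H donor from the radical step.

**Step 7**
Reactants: 9
Product: 10 3-methoxy-4-(3-methylbut-2-en-1-yl)-5-[(triisopropylsilyl)oxy]phenol
Conditions: [Ir(OMe)(cod)]2 (1.5 mol %), dtbpy (3 mol %), B2pin2, THF, 70 °C; then aq H2O2, NaHCO3, 0 °C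
Reagents that add atoms: hydrogen peroxide, OO (supplies the new phenol oxygen; boron from B2pin2 is not retained)
Why: Sterically governed Ir-catalysed aromatic C–H borylation reacts only at the one C–H with no ortho substituent (meta to both oxygens), and oxidation of the aryl–Bpin gives the phenol; the trisubstituted alkene is inert.

**Step 8**
Reactants: 10
Product: 11 2-iodo-3-methoxy-4-(3-methylbut-2-en-1-yl)-5-[(triisopropylsilyl)oxy]phenol
Conditions: I2 (1.0 equiv), NaHCO3, THF/H2O, 0 °C
Reagents that add atoms: iodine, II
Why: Electrophilic aromatic iodination of a very electron-rich phenol: the para position is blocked by prenyl and the ortho position next to OTIPS is shielded, so iodine enters between OH and OMe (the future C4a).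

**Step 9**
Reactants: 11; 6
Product: 12 1-({2-[2,4-bis(methoxymethoxy)-3-(3-methylbut-2-en-1-yl)phenyl]prop-2-en-1-yl}oxy)-2-iodo-3-methoxy-4-(3-methylbut-2-en-1-yl)-5-[(triisopropylsilyl)oxy]benzene (achiral)
Conditions: PPh3, DIAD, toluene, 0 °C → rt
Reagents that add atoms: none
Why: Mitsunobu etherification of the acidic o-iodophenol with the primary allylic alcohol forms O1–C2 (SN2 and SN2′ give the same ether for a 2-substituted allyl unit).

**Step 10 (key step)**
Reactants: 12
Product: 13 (3R)-3-[2,4-bis(methoxymethoxy)-3-(3-methylbut-2-en-1-yl)phenyl]-5-methoxy-6-(3-methylbut-2-en-1-yl)-7-[(triisopropylsilyl)oxy]-3,4-dihydro-2H-chromene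
Conditions: 4CzIPN (2 mol %), n-Bu3N (3 equiv), homochiral cysteine β-turn peptide thiol (e.g. Boc-Cys-Pro-Aib-Phe-NMe2 type with Pro opposite in handedness to Cys and Phe, 20 mol %), MeCN, 450 nm LEDs, −20 °C
Reagents that add atoms: none
Why: Proposed new method: the α-aminoalkyl radical from photo-oxidised Bu3N abstracts iodine to give the C4a aryl radical, which closes 6-endo onto the CH2 terminus of the α-aryl alkene (the hindered, aryl-bearing internal carbon disfavours 5-exo, and any 5-exo radical can reach the same radical by neophyl-type ring expansion), forming C4–C4a and a tertiary benzylic C3 radical; this radical cannot take H from amine or solvent at a useful rate, so C3–H is formed by H-atom transfer from the chiral thiol, whose peptide N–H groups can bind the 2′-OMOM oxygens next to the radical centre to differentiate its faces (catalyst antipode giving 3R chosen by screening), and the thiyl radical is returned to thiol by the reduced photocatalyst and ammonium; the closest known reactions are photoredox/thiol-cocatalysed aryl-radical hydroarylation of alkenes, 6-endo aryl-radical cyclisations onto α-substituted styrenes, and enantioselective H-atom transfer from homochiral carbohydrate or peptide thiols to prochiral tertiary radicals.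

**Step 11**
Reactants: 13
Product: 14 licoricidin, 4-[(3R)-7-hydroxy-5-methoxy-6-(3-methylbut-2-en-1-yl)-3,4-dihydro-2H-chromen-3-yl]-2-(3-methylbut-2-en-1-yl)benzene-1,3-diol
Conditions: TBAF, THF, 0 °C; then 2 M HCl, MeOH, 40 °C (one pot, two stages)
Reagents that add atoms: none
Why: Fluoride cleaves the aryl silyl ether and dilute acid hydrolyses the MOM acetals; C3 has no acidifying neighbour, so the stereocentre is untouched.

## Compound list

1 | resorcinol (benzene-1,3-diol) | Oc1cccc(O)c1 | starting material
2 | 1,3-bis(methoxymethoxy)benzene | COCOc1cccc(OCOC)c1 | intermediate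
3 | prenyl bromide (1-bromo-3-methylbut-2-ene) | CC(C)=CCBr | starting material
4 | 1,3-bis(methoxymethoxy)-2-(3-methylbut-2-en-1-yl)benzene | COCOc1cccc(OCOC)c1CC=C(C)C | intermediate
5 | 2-bromoprop-2-en-1-ol | OCC(Br)=C | starting material
6 | 2-[2,4-bis(methoxymethoxy)-3-(3-methylbut-2-en-1-yl)phenyl]prop-2-en-1-ol | C=C(CO)c1ccc(OCOC)c(CC=C(C)C)c1OCOC | intermediate
7 | 2-(3-methylbut-2-en-1-yl)benzene-1,3-diol | CC(C)=CCc1c(O)cccc1O | intermediate
8 | 3-methoxy-2-(3-methylbut-2-en-1-yl)phenol | COc1cccc(O)c1CC=C(C)C | intermediate
9 | [3-methoxy-2-(3-methylbut-2-en-1-yl)phenoxy]triisopropylsilane | COc1cccc(O[Si](C(C)C)(C(C)C)C(C)C)c1CC=C(C)C | intermediate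
10 | 3-methoxy-4-(3-methylbut-2-en-1-yl)-5-[(triisopropylsilyl)oxy]phenol | COc1cc(O)cc(O[Si](C(C)C)(C(C)C)C(C)C)c1CC=C(C)C | intermediate
11 | 2-iodo-3-methoxy-4-(3-methylbut-2-en-1-yl)-5-[(triisopropylsilyl)oxy]phenol | COc1c(I)c(O)cc(O[Si](C(C)C)(C(C)C)C(C)C)c1CC=C(C)C | intermediate
12 | o-iodoaryl 2-arylallyl ether (name in step 9; achiral) | COc1c(I)c(OCC(=C)c2ccc(OCOC)c(CC=C(C)C)c2OCOC)cc(O[Si](C(C)C)(C(C)C)C(C)C)c1CC=C(C)C | intermediate
13 | (3R)-7-O-TIPS-2′,4′-bis-O-MOM-licoricidin (name in step 10) | COc1c(CC=C(C)C)c(O[Si](C(C)C)(C(C)C)C(C)C)cc2c1C[C@H](c1ccc(OCOC)c(CC=C(C)C)c1OCOC)CO2 | intermediate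
14 | licoricidin, (3R) | COc1c(CC=C(C)C)c(O)cc2c1C[C@H](c1ccc(O)c(CC=C(C)C)c1O)CO2 | target

## Step count and main risks

Total steps: 11. Longest linear sequence: 10 (steps 1, 2, 4, 5, 6, 7, 8, 9, 10, 11); step 3 is the one-step B-ring branch from the shared intermediate 4.

Steps most likely to fail:

1. **Step 10.** The enantioselectivity of the thiol H-atom transfer is unproven for a radical with no strong binding group. Secondary risks are 5-exo leakage and β-scission of the C2–O1 bond. Fallback: set C3 before the radical step. Alkylate 11 with methyl 4-bromocrotonate, carry out a Rh/BINAP asymmetric 1,4-addition of the B-ring boronic acid, then close C4–C4a by a Ni-catalysed intramolecular decarboxylative (redox-active ester) aryl–alkyl coupling, so the radical step only closes the ring.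
2. **Step 8.** The ortho-iodination may give the wrong regioisomer, di-iodide, or attack on the prenyl alkene. Fallback: replace electrophilic substitution by directed metalation. Protect 10 as its MOM ether, lithiate (only the site between OMOM and OMe is available, since OTIPS neither directs nor leaves its neighbour accessible), quench with I2, and remove the MOM group with mild acid.
3. **Step 3.** The second lithiation of 4 may deprotonate the benzylic/allylic CH2 instead, and the electron-rich o-alkoxy boronate may protodeboronate. Fallback: fix the site with a halogen. Brominate resorcinol to 4-bromoresorcinol, MOM-protect, deprotonate between the OMOM groups with LiTMP and prenylate, then use Br/Li exchange (t-BuLi, −78 °C), transmetalate to zinc, and run a Negishi coupling with the silyl ether of 5.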